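**Plan**

- Locants: the 4-hydroxyphenyl flavanone half is unprimed, the 4-methoxyphenyl half is double-primed. Retrosynthetic cuts, in order: the five benzyl ethers; C3–C4 of the unprimed pyranone ring (retro 1,2-acyl shift, so this six-membered ring comes from a 2-aryl-benzofuran-3-one) together with C3''–C4'' of the other pyranone ring (retro acyl-radical closure); the aryl ether O1''–C2''; the quaternary C–vinyl bond.
- Enabling feature: C2 is a benzylic carbon bearing the ring oxygen O1, so a radical there is strongly stabilised. The C4 carbonyl can therefore migrate from C2 to the neighbouring carbon (ring O1–C2–C4–C4a–C8a grows to O1–C2–C3–C4–C4a–C8a), and the C4(=O)–C3–C3''–C4''(=O) 1,4-diketone becomes an alkene C3=C3'' held between an aroyl radical and a ketone.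
- Forward: benzofuranone → 2-arylation → asymmetric vinylic substitution (quaternary carbon) → carbinol → aryl allyl ether → selenoester. One radical chain then closes the double-primed pyranone ring (6-exo) and enlarges the furanone to the unprimed pyranone ring; hydrogenolysis ends the route.
- Stereochemistry: C2'' from a reagent-controlled carbinol carried through a stereoretentive allylic substitution; C2 by relay from the catalyst-set quaternary carbon during the cascade; C3 and C3'' by equilibration to the trans (diequatorial) arrangement beside each fixed C2.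

Key step: step 11

Assumption: the named antipode of each chiral catalyst (steps 4 and 5) is the one expected by analogy with the parent reactions to give the drawn configuration; the drawn SMILES define what each step is meant to deliver.

Step 1
Reactants: 1 4,6-dihydroxy-1-benzofuran-3(2H)-one
Product: 2 4,6-bis(benzyloxy)-1-benzofuran-3(2H)-one
Conditions: BnBr (2.2 equiv), K2CO3, DMF, 0 °C to rt
Reagents that add atoms: benzyl bromide BrCc1ccccc1
Why: Williamson etherification of both phenols, phenoxide O-alkylation being faster than C-alkylation of the C2 methylene under carbonate conditions.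

Step 2
Reactants: 2 4,6-bis(benzyloxy)-1-benzofuran-3(2H)-one; 3 1-(benzyloxy)-4-bromobenzene
Product: 4 rac-4,6-bis(benzyloxy)-2-[4-(benzyloxy)phenyl]-1-benzofuran-3(2H)-one
Conditions: Pd2(dba)3 (2 mol %), XPhos (5 mol %), NaOt-Bu, toluene, 80 °C, Ar
Reagents that add atoms: none
Why: Pd-catalysed α-arylation of the ketone enolate should stop at monoarylation because the product enolate is tertiary and hindered; C2 stays enolisable and is fixed only in step 4.

Step 3
Reactants: 5 4-methoxybenzoyl chloride; 6 acetylene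
Product: 7 (E)-3-chloro-1-(4-methoxyphenyl)prop-2-en-1-one
Conditions: AlCl3, CH2Cl2, 0 °C
Reagents that add atoms: none
Why: Friedel–Crafts-type chloroacylation of acetylene by the acylium/tetrachloroaluminate pair should give the trans β-chlorovinyl ketone.

Step 4
Reactants: 4 rac-4,6-bis(benzyloxy)-2-[4-(benzyloxy)phenyl]-1-benzofuran-3(2H)-one; 7 (E)-3-chloro-1-(4-methoxyphenyl)prop-2-en-1-one
Product: 8 (2S)-4,6-bis(benzyloxy)-2-[4-(benzyloxy)phenyl]-2-[(E)-3-(4-methoxyphenyl)-3-oxoprop-1-enyl]-1-benzofuran-3(2H)-one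
Conditions: O-(1-adamantoyl)-N-(9-anthracenylmethyl)dihydrocinchoninium chloride (10 mol %), aq. Cs2CO3, toluene, −30 °C, Ar
Reagents that add atoms: none
Why: asymmetric nucleophilic vinylic substitution (conjugate addition–chloride elimination) under chiral phase-transfer catalysis, in which the soft aryl-stabilised enolate attacks through carbon with retention of the E geometry and the chiral ammonium ion pair shields one enolate face to set the (S) quaternary carbon.

Step 5
Reactants: 8 (2S)-4,6-bis(benzyloxy)-2-[4-(benzyloxy)phenyl]-2-[(E)-3-(4-methoxyphenyl)-3-oxoprop-1-enyl]-1-benzofuran-3(2H)-one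
Product: 9 (2S)-4,6-bis(benzyloxy)-2-[4-(benzyloxy)phenyl]-2-[(1E,3S)-3-hydroxy-3-(4-methoxyphenyl)prop-1-enyl]-1-benzofuran-3(2H)-one
Conditions: (R)-2-methyl-CBS-oxazaborolidine (20 mol %), catecholborane, toluene, −78 °C
Reagents that add atoms: none
Why: Corey–Bakshi–Shibata 1,2-reduction of the enone carbonyl, with the catalyst (aryl as the large group) setting the (S) carbinol while the hindered, electron-rich furanone carbonyl is left untouched.

Step 6
Reactants: 9 (2S)-4,6-bis(benzyloxy)-2-[4-(benzyloxy)phenyl]-2-[(1E,3S)-3-hydroxy-3-(4-methoxyphenyl)prop-1-enyl]-1-benzofuran-3(2H)-one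
Product: 10 methyl (1S,2E)-1-(4-methoxyphenyl)-3-{(2S)-4,6-bis(benzyloxy)-2-[4-(benzyloxy)phenyl]-3-oxo-2,3-dihydro-1-benzofuran-2-yl}prop-2-enyl carbonate
Conditions: ClCO2Me, pyridine, DMAP (cat.), CH2Cl2, −20 °C
Reagents that add atoms: methyl chloroformate COC(=O)Cl
Why: O-acylation of the secondary alcohol, which breaks no bond to the stereocentre.

Step 7
Reactants: 11 2,4,6-trihydroxybenzaldehyde
Product: 12 2,4-bis(benzyloxy)-6-hydroxybenzaldehyde
Conditions: BnBr (2.05 equiv), K2CO3, DMF, 0 °C to rt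
Reagents that add atoms: benzyl bromide BrCc1ccccc1
Why: Williamson etherification in which the 4-OH and one 2-OH are alkylated while the remaining ortho hydroxyl, hydrogen-bonded to the aldehyde, is the least nucleophilic and stays free when the bromide is limited to two equivalents.

Step 8
Reactants: 10 methyl (1S,2E)-1-(4-methoxyphenyl)-3-{(2S)-4,6-bis(benzyloxy)-2-[4-(benzyloxy)phenyl]-3-oxo-2,3-dihydro-1-benzofuran-2-yl}prop-2-enyl carbonate; 12 2,4-bis(benzyloxy)-6-hydroxybenzaldehyde
Product: 13 2,4-bis(benzyloxy)-6-[(1S,2E)-1-(4-methoxyphenyl)-3-{(2S)-4,6-bis(benzyloxy)-2-[4-(benzyloxy)phenyl]-3-oxo-2,3-dihydro-1-benzofuran-2-yl}prop-2-enyloxy]benzaldehyde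
Conditions: Pd2(dba)3·CHCl3 (2.5 mol %), PPh3 (10 mol %), THF, 0 °C to rt
Reagents that add atoms: none
Why: Tsuji–Trost allylic etherification in which ionisation with inversion gives the syn,syn π-allyl complex and the phenoxide attacks anti to the metal at the anisyl terminus (the other terminus is neopentyl-like beside the quaternary carbon), so the ether carbon forms with net retention (S) and the alkene stays E.

Step 9
Reactants: 13 2,4-bis(benzyloxy)-6-[(1S,2E)-1-(4-methoxyphenyl)-3-{(2S)-4,6-bis(benzyloxy)-2-[4-(benzyloxy)phenyl]-3-oxo-2,3-dihydro-1-benzofuran-2-yl}prop-2-enyloxy]benzaldehyde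
Product: 14 2,4-bis(benzyloxy)-6-[(1S,2E)-1-(4-methoxyphenyl)-3-{(2S)-4,6-bis(benzyloxy)-2-[4-(benzyloxy)phenyl]-3-oxo-2,3-dihydro-1-benzofuran-2-yl}prop-2-enyloxy]benzoic acid
Conditions: NaClO2, NaH2PO4, 2-methyl-2-butene (excess), t-BuOH/THF/H2O, rt
Reagents that add atoms: sodium chlorite [Na+].[O-]Cl=O
Why: Pinnick oxidation of the aryl aldehyde, with the alkene scavenger trapping hypochlorous acid before it can chlorinate the electron-rich rings or the hindered substrate alkene.

Step 10
Reactants: 14 2,4-bis(benzyloxy)-6-[(1S,2E)-1-(4-methoxyphenyl)-3-{(2S)-4,6-bis(benzyloxy)-2-[4-(benzyloxy)phenyl]-3-oxo-2,3-dihydro-1-benzofuran-2-yl}prop-2-enyloxy]benzoic acid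
Product: 15 Se-phenyl 2,4-bis(benzyloxy)-6-[(1S,2E)-1-(4-methoxyphenyl)-3-{(2S)-4,6-bis(benzyloxy)-2-[4-(benzyloxy)phenyl]-3-oxo-2,3-dihydro-1-benzofuran-2-yl}prop-2-enyloxy]benzenecarboselenoate
Conditions: N-(phenylselanyl)phthalimide, PBu3, CH2Cl2, −20 °C to rt
Reagents that add atoms: N-(phenylselanyl)phthalimide O=C1c2ccccc2C(=O)N1[Se]c1ccccc1
Why: phosphine-mediated selenoesterification through an acyloxyphosphonium ion, a method that tolerates 2,6-disubstituted benzoic acids and touches no stereocentre.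

Step 11
Reactants: 15 Se-phenyl 2,4-bis(benzyloxy)-6-[(1S,2E)-1-(4-methoxyphenyl)-3-{(2S)-4,6-bis(benzyloxy)-2-[4-(benzyloxy)phenyl]-3-oxo-2,3-dihydro-1-benzofuran-2-yl}prop-2-enyloxy]benzenecarboselenoate
Product: 21 (2S,3R,2''S,3''R)-5,5'',7,7''-tetrakis(benzyloxy)-2-[4-(benzyloxy)phenyl]-2''-(4-methoxyphenyl)-3,3''-bichromane-4,4''-dione, via aroyl radical 16 (not isolated), via alkyl radical 17 (not isolated), via cyclopropyloxy radical 18 (not isolated), via benzylic radical 19 (not isolated), via cis epimer 20 (not isolated)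
Conditions: Bu3SnH (1.3 equiv) and AIBN (0.3 equiv) added by syringe pump over 8 h, PhH (0.004 M), 80 °C; then Et3N, CH2Cl2/MeOH, rt
Reagents that add atoms: none
Why: Proposed new method: the stannyl radical takes PhSe from 15, aroyl radical 16 closes the double-primed pyranone ring by 6-exo-trig addition to the near alkene carbon, the resulting secondary radical 17 adds 3-exo-trig to the furanone carbonyl, and β-scission of cyclopropyloxy radical 18 at the old C2–C(=O) bond turns the five-membered O1–C2–C(=O)–C3a–C7a ring into the six-membered pyranone (a net 1,2-acyl shift that inserts the former vinyl carbon as C3) and leaves radical 19 at C2, benzylic and bearing the ring oxygen, which is reduced by Bu3SnH. The closest known reactions are the acyl-radical 6-exo cyclisation of 2-(allyloxy)aroyl precursors to chroman-4-ones and the Dowd–Beckwith one-carbon ring expansion of 2-(halomethyl) β-keto esters; new here are their coupling in one chain and an aryl plus ring-oxygen pair in place of the ester as the radical-stabilising group at the migration origin. C2'' is untouched and C3'' forms trans to the equatorial anisyl group in a chair-like transition state; the configuration of C2 is relayed from the quaternary carbon, because in 18 the large C3 substituent takes the cyclopropane face away from the aryl and O-radical groups, which fixes C3, and Bu3SnH then delivers H to planar 19 anti to this pseudoaxial substituent to give cis epimer 20 with (2S) configuration. Et3N finally equilibrates the enolisable C3 and C3'' to the diequatorial trans arrangement beside the fixed C2 and C2'', which gives 21. The step needs 6-exo over 7-endo closure (secured by the quaternary carbon that blocks the distal alkene carbon), acyl shift over aryl shift and over β-loss of the aryloxyl group (the acyl shift is the fastest 1,2-shift open to a β-keto radical and gives the most stabilised radical), and ring expansion before reduction of 17 (secured by slow addition of Bu3SnH at high dilution).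

Step 12
Reactants: 21 (2S,3R,2''S,3''R)-5,5'',7,7''-tetrakis(benzyloxy)-2-[4-(benzyloxy)phenyl]-2''-(4-methoxyphenyl)-3,3''-bichromane-4,4''-dione
Product: 22 (2S,3R,2''S,3''R)-5,5'',7,7''-tetrahydroxy-2-(4-hydroxyphenyl)-2''-(4-methoxyphenyl)-3,3''-bichromane-4,4''-dione (CNP0196568.1)
Conditions: H2 (1 atm), 10% Pd/C, EtOAc/MeOH, rt
Reagents that add atoms: none
Why: hydrogenolysis of the five benzyl ethers under neutral conditions should leave the aryl methyl ether and all four stereocentres untouched, since no base is present to open a pyranone ring.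

**Compound list**

1 | 4,6-dihydroxy-1-benzofuran-3(2H)-one | O=C1COc2cc(O)cc(O)c12 | starting material
2 | 4,6-bis(benzyloxy)-1-benzofuran-3(2H)-one | O=C1COc2cc(OCc3ccccc3)cc(OCc3ccccc3)c12 | intermediate
3 | 1-(benzyloxy)-4-bromobenzene | Brc1ccc(OCc2ccccc2)cc1 | starting material
4 | rac-4,6-bis(benzyloxy)-2-[4-(benzyloxy)phenyl]-1-benzofuran-3(2H)-one | O=C1C(c2ccc(OCc3ccccc3)cc2)Oc2cc(OCc3ccccc3)cc(OCc3ccccc3)c12 | intermediate
5 | 4-methoxybenzoyl chloride | COc1ccc(C(=O)Cl)cc1 | starting material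
6 | acetylene | C#C | starting material
7 | (E)-3-chloro-1-(4-methoxyphenyl)prop-2-en-1-one | COc1ccc(C(=O)/C=C/Cl)cc1 | intermediate
8 | (2S)-quaternary E-enone | COc1ccc(C(=O)/C=C/[C@@]2(c3ccc(OCc4ccccc4)cc3)Oc3cc(OCc4ccccc4)cc(OCc4ccccc4)c3C2=O)cc1 | intermediate
9 | (2S)-quaternary (3S)-allylic alcohol | COc1ccc([C@@H](O)/C=C/[C@@]2(c3ccc(OCc4ccccc4)cc3)Oc3cc(OCc4ccccc4)cc(OCc4ccccc4)c3C2=O)cc1 | intermediate
10 | methyl carbonate of 9 | COc1ccc([C@@H](OC(=O)OC)/C=C/[C@@]2(c3ccc(OCc4ccccc4)cc3)Oc3cc(OCc4ccccc4)cc(OCc4ccccc4)c3C2=O)cc1 | intermediate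
11 | 2,4,6-trihydroxybenzaldehyde | O=Cc1c(O)cc(O)cc1O | starting material
12 | 2,4-bis(benzyloxy)-6-hydroxybenzaldehyde | O=Cc1c(O)cc(OCc2ccccc2)cc1OCc1ccccc1 | intermediate
13 | (S)-aryl allyl ether aldehyde | COc1ccc([C@@H](Oc2cc(OCc3ccccc3)cc(OCc3ccccc3)c2C=O)/C=C/[C@@]2(c3ccc(OCc4ccccc4)cc3)Oc3cc(OCc4ccccc4)cc(OCc4ccccc4)c3C2=O)cc1 | intermediate
14 | benzoic acid from 13 | COc1ccc([C@@H](Oc2cc(OCc3ccccc3)cc(OCc3ccccc3)c2C(=O)O)/C=C/[C@@]2(c3ccc(OCc4ccccc4)cc3)Oc3cc(OCc4ccccc4)cc(OCc4ccccc4)c3C2=O)cc1 | intermediate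
15 | Se-phenyl selenoester of 14 | COc1ccc([C@@H](Oc2cc(OCc3ccccc3)cc(OCc3ccccc3)c2C(=O)[Se]c2ccccc2)/C=C/[C@@]2(c3ccc(OCc4ccccc4)cc3)Oc3cc(OCc4ccccc4)cc(OCc4ccccc4)c3C2=O)cc1 | intermediate
16 | aroyl radical from 15 | COc1ccc([C@@H](Oc2cc(OCc3ccccc3)cc(OCc3ccccc3)c2[C]=O)/C=C/[C@@]2(c3ccc(OCc4ccccc4)cc3)Oc3cc(OCc4ccccc4)cc(OCc4ccccc4)c3C2=O)cc1 | intermediate
17 | alkyl radical after closure of the double-primed pyranone ring (radical CH between C3'' and the quaternary carbon) | COc1ccc([C@H]2Oc3cc(OCc4ccccc4)cc(OCc4ccccc4)c3C(=O)[C@@H]2[CH][C@@]2(c3ccc(OCc4ccccc4)cc3)Oc3cc(OCc4ccccc4)cc(OCc4ccccc4)c3C2=O)cc1 | intermediate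
18 | cyclopropyloxy radical (cyclopropane fused to the dihydrobenzofuran, oxygen-centred radical) | COc1ccc([C@H]2Oc3cc(OCc4ccccc4)cc(OCc4ccccc4)c3C(=O)[C@@H]2[C@H]2[C@@]3(c4ccc(OCc5ccccc5)cc4)Oc4cc(OCc5ccccc5)cc(OCc5ccccc5)c4[C@@]23[O])cc1 | intermediate
19 | ring-expanded C2 benzylic radical (3S,2''S,3''R) | COc1ccc([C@H]2Oc3cc(OCc4ccccc4)cc(OCc4ccccc4)c3C(=O)[C@@H]2[C@@H]2C(=O)c3c(OCc4ccccc4)cc(OCc4ccccc4)cc3O[C]2c2ccc(OCc3ccccc3)cc2)cc1 | intermediate
20 | (2S,3S,2''S,3''R) cis epimer of 21 | COc1ccc([C@H]2Oc3cc(OCc4ccccc4)cc(OCc4ccccc4)c3C(=O)[C@@H]2[C@@H]2C(=O)c3c(OCc4ccccc4)cc(OCc4ccccc4)cc3O[C@@H]2c2ccc(OCc3ccccc3)cc2)cc1 | intermediate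
21 | (2S,3R,2''S,3''R)-5,5'',7,7''-tetrakis(benzyloxy)-2-[4-(benzyloxy)phenyl]-2''-(4-methoxyphenyl)-3,3''-bichromane-4,4''-dione | COc1ccc([C@H]2Oc3cc(OCc4ccccc4)cc(OCc4ccccc4)c3C(=O)[C@@H]2[C@H]2C(=O)c3c(OCc4ccccc4)cc(OCc4ccccc4)cc3O[C@@H]2c2ccc(OCc3ccccc3)cc2)cc1 | intermediate
22 | (2S,3R,2''S,3''R)-5,5'',7,7''-tetrahydroxy-2-(4-hydroxyphenyl)-2''-(4-methoxyphenyl)-3,3''-bichromane-4,4''-dione | COc1ccc([C@H]2Oc3cc(O)cc(O)c3C(=O)[C@@H]2[C@H]2C(=O)c3c(O)cc(O)cc3O[C@@H]2c2ccc(O)cc2)cc1 | target

**Totals and risks**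

Total step count: 12. Longest linear sequence: 10 steps (steps 1, 2, 4, 5, 6, 8, 9, 10, 11, 12).

Steps most likely to fail:

1. Step 11 (Proposed new method). Two processes may intervene: hydrogen transfer to the cyclised alkyl radical before the 3-exo closure and scission, and poor facial selectivity in the closure or in the H delivery, which would erode the relay to C2. The fallback uses known chemistry, sets out from 12 and comes back at 21. MeMgBr adds to the aldehyde to give 1-[2,4-bis(benzyloxy)-6-hydroxyphenyl]ethanol F1, and MnO2 oxidises it to 1-[2,4-bis(benzyloxy)-6-hydroxyphenyl]ethanone F2. DMF dimethyl acetal gives the enaminone F3, which HCl closes to 5,7-bis(benzyloxy)chromone F4. Rhodium-catalysed asymmetric 1,4-addition ([Rh(OH)(cod)]2, chiral bisphosphine) of 4-methoxyphenylboronic acid gives (2S)-5,7-bis(benzyloxy)-2-(4-methoxyphenyl)chroman-4-one F5; the same addition of 4-(benzyloxy)phenylboronic acid gives (2S)-5,7-bis(benzyloxy)-2-[4-(benzyloxy)phenyl]chroman-4-one F6. Soft enolisation of F5 with i-Pr2Si(OTf)2/Et3N gives the silyl triflate enol ether F7, which is joined with F6 (Et3N) to the mixed diisopropylsilyl bis-enol ether F8. Oxidation with (NH4)2Ce(NO3)6/NaHCO3 in MeCN at −20 °C should couple the two enol ethers within the silicon tether, each new bond forming trans to the neighbouring aryl group, and brief Et3N equilibration should give 21.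

2. Step 4. The ambident enolate may react through oxygen, and face selection at the quaternary carbon may be low. The fallback sets out from 4 and 7 and comes back at 9. Achiral phase-transfer conditions (Bu4NBr, K2CO3, toluene) give the racemic enone F9. The reduction of step 5 then gives 9 together with its quaternary-carbon epimer F10; the two are diastereomers and are separated by chromatography.

3. Step 8. Re-ionisation of the anisyl-activated allyl ether, or exchange between palladium centres, may erode the configuration of the ether carbon, and attack at the wrong allyl terminus is possible. The fallback sets out from 8 and comes back at 13. Reduction with the (S)-configured oxazaborolidine gives the (3R)-allylic alcohol F11. Mitsunobu etherification with 12 (PPh3, DIAD, toluene, −20 °C) inverts the carbinol carbon and gives 13 without a π-allyl intermediate.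

**Further compounds**

F1 | step 11 | 1-[2,4-bis(benzyloxy)-6-hydroxyphenyl]ethanol | CC(O)c1c(O)cc(OCc2ccccc2)cc1OCc1ccccc1
F2 | step 11 | 1-[2,4-bis(benzyloxy)-6-hydroxyphenyl]ethanone | CC(=O)c1c(O)cc(OCc2ccccc2)cc1OCc1ccccc1
F3 | step 11 | (E)-1-[2,4-bis(benzyloxy)-6-hydroxyphenyl]-3-(dimethylamino)prop-2-en-1-one | CN(C)/C=C/C(=O)c1c(O)cc(OCc2ccccc2)cc1OCc1ccccc1
F4 | step 11 | 5,7-bis(benzyloxy)-4H-chromen-4-one | O=c1ccoc2cc(OCc3ccccc3)cc(OCc3ccccc3)c12
F5 | step 11 | (2S)-5,7-bis(benzyloxy)-2-(4-methoxyphenyl)chroman-4-one | COc1ccc([C@H]2Oc3cc(OCc4ccccc4)cc(OCc4ccccc4)c3C(=O)C2)cc1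
F6 | step 11 | (2S)-5,7-bis(benzyloxy)-2-[4-(benzyloxy)phenyl]chroman-4-one | c1ccccc1COc1ccc([C@H]2Oc3cc(OCc4ccccc4)cc(OCc4ccccc4)c3C(=O)C2)cc1
F7 | step 11 | diisopropyl(triflyloxy)silyl enol ether of F5 | COc1ccc([C@H]2Oc3cc(OCc4ccccc4)cc(OCc4ccccc4)c3C(O[Si](OS(=O)(=O)C(F)(F)F)(C(C)C)C(C)C)=C2)cc1
F8 | step 11 | mixed diisopropylsilyl bis-enol ether of F5 and F6 | COc1ccc([C@H]2Oc3cc(OCc4ccccc4)cc(OCc4ccccc4)c3C(O[Si](C(C)C)(C(C)C)OC3=C[C@@H](c4ccc(OCc5ccccc5)cc4)Oc4cc(OCc5ccccc5)cc(OCc5ccccc5)c34)=C2)cc1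
F9 | step 4 | racemic enone (8 without control at the quaternary carbon) | COc1ccc(C(=O)/C=C/C2(c3ccc(OCc4ccccc4)cc3)Oc3cc(OCc4ccccc4)cc(OCc4ccccc4)c3C2=O)cc1
F10 | step 4 | (2R)-quaternary (3S)-allylic alcohol, epimer of 9 | COc1ccc([C@@H](O)/C=C/[C@]2(c3ccc(OCc4ccccc4)cc3)Oc3cc(OCc4ccccc4)cc(OCc4ccccc4)c3C2=O)cc1
F11 | step 8 | (2S)-quaternary (3R)-allylic alcohol | COc1ccc([C@H](O)/C=C/[C@@]2(c3ccc(OCc4ccccc4)cc3)Oc3cc(OCc4ccccc4)cc(OCc4ccccc4)c3C2=O)cc1
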